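**Numbering used:** cyclohexane positions as in the name of the target: C1 (quaternary; CH3 and CH2OAr), C2 (CH–CH3), C3 and C4 (ring CH2), C5 (carries the exocyclic isopropylidene), C6 (CH carrying the 3-hydroxypropyl chain). ArOH is isofraxidin.

**Assumption:** the (4S,5S)-bromodiazaborolidine is taken to give the (2S,3S) acid 11 in step 5; if the sense proves to be the reverse, the (4R,5R) reagent is used and nothing else changes.

## Retrosynthetic overview

1. The coumarin is bought as isofraxidin; the only ring to build is the cyclohexane, and it is closed last, at the C3–C4 bond.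
2. Enabling feature: C4 is allylic to the exocyclic C5=C(CH3)2 bond, and C3 becomes allylic once the C2 methyl is written as an exocyclic methylene. The ring is then the union of a 2-substituted allyl radical (C3 side) with the CH2 terminus of a 2,3-disubstituted buta-1,3-diene (C4/C5 side), and the diene collapses to the isopropylidene.
3. C2 is set after ring closure by hydrogen-atom-transfer hydrogenation of the C2 methylene, with the chair locked by allylic 1,3-strain between the C5 isopropylidene and the C6 chain.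
4. C1 and C6 come from an enantioselective boron-enolate Ireland–Claisen rearrangement of an (E)-2,3-dimethylbut-2-ene-1,4-diyl ester that already carries the isofraxidin ether, so no neopentyl etherification is needed.
5. After the rearrangement the carboxyl group becomes the diene (Stille acylation, methylenation) and the isopropenyl group becomes the allylic bromide (SeO2, Appel).

Key step: step 10

## Route

Step 1
Reactants: 1 δ-valerolactone
Product: 4 5-[(tert-butyldiphenylsilyl)oxy]pentanoic acid, via sodium 5-hydroxypentanoate 2 (not isolated), via silyl ester of the silyl ether 3 (not isolated)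
Conditions: NaOH (1 equiv), H2O/MeOH, rt, evaporate; TBDPSCl (2.2 equiv), imidazole, DMF, rt; AcOH/THF/H2O, rt
Reagents that add atoms: sodium hydroxide [Na+].[OH-]; tert-butyl(chloro)diphenylsilane CC(C)(C)[Si](Cl)(c1ccccc1)c1ccccc1
Why: Saponification of the lactone, exhaustive silylation and selective hydrolysis of the silyl ester, which is cleaved far faster than the primary silyl ether (protecting-group chemistry).

Step 2
Reactants: 5 2,3-dimethylbuta-1,3-diene
Product: 6 (2E)-1,4-dibromo-2,3-dimethylbut-2-ene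
Conditions: Br2 (1 equiv), CHCl3, −20 °C; recrystallise
Reagents that add atoms: bromine BrBr
Why: Electrophilic 1,4-addition of bromine to the diene should give the thermodynamically preferred, crystalline E-1,4-dibromide.

Step 3
Reactants: 6 (2E)-1,4-dibromo-2,3-dimethylbut-2-ene (3 equiv); 7 isofraxidin
Product: 8 7-{[(2E)-4-bromo-2,3-dimethylbut-2-en-1-yl]oxy}-6,8-dimethoxy-2H-chromen-2-one
Conditions: K2CO3, acetone, reflux
Reagents that add atoms: none
Why: Williamson etherification: the acidic coumarin phenoxide displaces one primary allylic bromide by SN2, excess dibromide suppresses the bis-ether, and the E geometry is untouched.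

Step 4
Reactants: 8 bromo ether; 4 5-[(tert-butyldiphenylsilyl)oxy]pentanoic acid
Product: 9 (2E)-4-[(6,8-dimethoxy-2-oxo-2H-chromen-7-yl)oxy]-2,3-dimethylbut-2-en-1-yl 5-[(tert-butyldiphenylsilyl)oxy]pentanoate
Conditions: Cs2CO3, DMF, rt
Reagents that add atoms: none
Why: O-Alkylation of the caesium carboxylate by the primary allylic bromide (SN2) gives the allyl ester under conditions that leave the coumarin and the silyl ether alone.

Step 5
Reactants: 9 allyl ester
Product: 11 (2S,3S)-2-{3-[(tert-butyldiphenylsilyl)oxy]propyl}-3-{[(6,8-dimethoxy-2-oxo-2H-chromen-7-yl)oxy]methyl}-3,4-dimethylpent-4-enoic acid, via Z(O) boron ketene acetal 10 (not isolated)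
Conditions: (4S,5S)-2-bromo-4,5-diphenyl-1,3-bis{[3,5-bis(trifluoromethyl)phenyl]sulfonyl}-1,3,2-diazaborolidine (1.2 equiv), i-Pr2NEt, CH2Cl2, −78 °C; then −20 °C to 4 °C; aqueous work-up
Reagents that add atoms: none
Why: Enantioselective boron-enolate Ireland–Claisen rearrangement: soft enolisation gives the ketene acetal with the silyloxypropyl chain cis to O–B, whose chair transition state with the E alkene (CH2OAr pseudo-equatorial, CH3 pseudo-axial on the carbon that becomes quaternary) fixes the relative configuration of the future C1 and C6, while the C2-symmetric controller on boron selects the enolate face and so the absolute configuration, and no strong base meets the coumarin.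

Step 6
Reactants: 11 acid
Product: 13 (4S,5S)-4-{3-[(tert-butyldiphenylsilyl)oxy]propyl}-5-{[(6,8-dimethoxy-2-oxo-2H-chromen-7-yl)oxy]methyl}-2,5,6-trimethylhepta-1,6-dien-3-one, via acid chloride 12 (not isolated)
Conditions: (COCl)2, DMF (cat.), CH2Cl2, 0 °C to rt, evaporate; tributyl(prop-1-en-2-yl)stannane, PdCl2(PPh3)2 (cat.), toluene, 70 °C
Reagents that add atoms: tributyl(prop-1-en-2-yl)stannane CCCC[Sn](CCCC)(CCCC)C(C)=C
Why: Stille acylation of the acid chloride gives the isopropenyl ketone under neutral conditions, so the stereocentre next to the carbonyl is not epimerised and the coumarin lactone is not attacked.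

Step 7
Reactants: 13 enone
Product: 14 (4S,5S)-4-{3-[(tert-butyldiphenylsilyl)oxy]propyl}-5-{[(6,8-dimethoxy-2-oxo-2H-chromen-7-yl)oxy]methyl}-6-(hydroxymethyl)-2,5-dimethylhepta-1,6-dien-3-one
Conditions: SeO2 (cat.), t-BuOOH, CH2Cl2, rt
Reagents that add atoms: selenium dioxide O=[Se]=O (catalytic oxygen carrier); tert-butyl hydroperoxide CC(C)(C)OO (terminal oxygen source)
Why: Selenium dioxide allylic oxidation (ene reaction, then [2,3] shift) should attack only the electron-rich isolated isopropenyl group, whose methyl carries the only allylic hydrogens, and leave the electron-poor enone alkene alone.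

Step 8
Reactants: 14 hydroxy enone
Product: 15 (3S,4R)-7-[(tert-butyldiphenylsilyl)oxy]-3-{[(6,8-dimethoxy-2-oxo-2H-chromen-7-yl)oxy]methyl}-3-methyl-4-(3-methylbuta-1,3-dien-2-yl)-2-methylideneheptan-1-ol
Conditions: Zn, CH2Br2, TiCl4, THF/CH2Cl2, 0 °C to rt
Reagents that add atoms: dibromomethane BrCBr
Why: Takai–Lombardo methylenation converts the hindered enone into the 2,3-disubstituted buta-1,3-diene; the reagent is non-basic, so the adjacent stereocentre is safe, and it does not touch the lactone.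

Step 9
Reactants: 15 dienyl allylic alcohol
Product: 16 tert-butyl{[(4R,5S)-6-(bromomethyl)-5-{[(6,8-dimethoxy-2-oxo-2H-chromen-7-yl)oxy]methyl}-5-methyl-4-(3-methylbuta-1,3-dien-2-yl)hept-6-en-1-yl]oxy}diphenylsilane
Conditions: CBr4, PPh3, CH2Cl2, 0 °C
Reagents that add atoms: tetrabromomethane BrC(Br)(Br)Br
Why: Appel bromination of the primary allylic alcohol; SN2 and SN2′ displacement give the same bromide because both allyl termini are CH2 groups.

Step 10
Reactants: 16 allylic bromide
Product: 17 7-{[(1S,6R)-6-{3-[(tert-butyldiphenylsilyl)oxy]propyl}-1-methyl-2-methylidene-5-(propan-2-ylidene)cyclohexyl]methoxy}-6,8-dimethoxy-2H-chromen-2-one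
Conditions: Bu3SnH (1.3 equiv) and 1,1′-azobis(cyclohexanecarbonitrile) added by syringe pump, toluene (2 mM), 110 °C
Reagents that add atoms: none
Why: Bu3Sn• abstracts bromine to give a 2-substituted allyl radical whose CH2 terminus adds to the CH2 terminus of the diene that sits on the future C5, forming the C3–C4 bond; the new allyl radical then takes hydrogen from Bu3SnH at its primary terminus, which leaves the tetrasubstituted C5 isopropylidene. The closest known reaction type is the tin hydride reductive radical cyclisation of unsaturated halides onto 1,3-dienes. The six-membered carbocycle closes in the 6-endo-trig mode with respect to the attacked diene double bond. No stereocentre is formed, and C1 and C6 are not radical sites, so they cannot scramble. The step needs attack at that diene CH2 rather than at the internal carbon (five-membered ring, unstabilised radical) or the far CH2 (eight-membered ring), which ring size and allyl stabilisation of the adduct secure, and it needs hydrogen transfer at the unhindered primary terminus, which the bulk of the stannane and the more substituted alkene favour. Ring closure must also outrun reduction of the first allyl radical, which the low stationary stannane concentration, the high temperature and the fully substituted C1 in the tether should secure.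

Step 11
Reactants: 17 methylidene cyclohexane
Product: 18 7-{[(1R,2R,6R)-6-{3-[(tert-butyldiphenylsilyl)oxy]propyl}-1,2-dimethyl-5-(propan-2-ylidene)cyclohexyl]methoxy}-6,8-dimethoxy-2H-chromen-2-one
Conditions: Mn(dpm)3 (cat., dpm = dipivaloylmethanate), PhSiH3, t-BuOOH, i-PrOH, rt
Reagents that add atoms: none
Why: Hydrogen-atom-transfer hydrogenation (Mukaiyama-type manganese hydride): H• adds to the exocyclic CH2, and the tertiary C2 radical takes the second hydrogen under product-like control in the chair that holds the C6 chain axial (allylic 1,3-strain against the C5 isopropylidene) and the C1 CH2OAr axial, so the new methyl should end equatorial and trans to the C1 methyl; the 1,1-disubstituted alkene should react far faster than the tetrasubstituted isopropylidene and the electron-poor coumarin C3=C4 bond.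

Step 12
Reactants: 18 silyl ether
Product: 19 7-{[(1R,2R,6R)-6-(3-hydroxypropyl)-1,2-dimethyl-5-(propan-2-ylidene)cyclohexyl]methoxy}-6,8-dimethoxy-2H-chromen-2-one
Conditions: HF·pyridine, THF, 0 °C to rt
Reagents that add atoms: none
Why: Fluoride-mediated desilylation frees the primary alcohol without touching the lactone, the aryl ethers or the isopropylidene.

## Compound list

1 | δ-valerolactone (oxan-2-one) | O=C1CCCCO1 | starting material
2 | sodium 5-hydroxypentanoate | OCCCCC(=O)[O-].[Na+] | intermediate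
3 | tert-butyldiphenylsilyl 5-[(tert-butyldiphenylsilyl)oxy]pentanoate | CC(C)(C)[Si](OCCCCC(=O)O[Si](c1ccccc1)(c1ccccc1)C(C)(C)C)(c1ccccc1)c1ccccc1 | intermediate
4 | 5-[(tert-butyldiphenylsilyl)oxy]pentanoic acid | CC(C)(C)[Si](OCCCCC(=O)O)(c1ccccc1)c1ccccc1 | intermediate
5 | 2,3-dimethylbuta-1,3-diene | C=C(C)C(C)=C | starting material
6 | (2E)-1,4-dibromo-2,3-dimethylbut-2-ene | BrC/C(C)=C(\C)CBr | intermediate
7 | isofraxidin (7-hydroxy-6,8-dimethoxy-2H-chromen-2-one) | COc1cc2ccc(=O)oc2c(OC)c1O | starting material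
8 | 7-{[(2E)-4-bromo-2,3-dimethylbut-2-en-1-yl]oxy}-6,8-dimethoxy-2H-chromen-2-one | COc1cc2ccc(=O)oc2c(OC)c1OC/C(C)=C(\C)CBr | intermediate
9 | (2E)-4-[(6,8-dimethoxy-2-oxo-2H-chromen-7-yl)oxy]-2,3-dimethylbut-2-en-1-yl 5-[(tert-butyldiphenylsilyl)oxy]pentanoate | COc1cc2ccc(=O)oc2c(OC)c1OC/C(C)=C(\C)COC(=O)CCCCO[Si](c1ccccc1)(c1ccccc1)C(C)(C)C | intermediate
10 | Z(O) boron ketene acetal of 9 (chain cis to O–B; (4S,5S)-diazaborolidine on boron) | COc1cc2ccc(=O)oc2c(OC)c1OC/C(C)=C(\C)CO/C(OB3N(S(=O)(=O)c4cc(C(F)(F)F)cc(C(F)(F)F)c4)[C@@H](c4ccccc4)[C@H](c4ccccc4)N3S(=O)(=O)c3cc(C(F)(F)F)cc(C(F)(F)F)c3)=C/CCCO[Si](c3ccccc3)(c3ccccc3)C(C)(C)C | intermediate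
11 | (2S,3S)-2-{3-[(tert-butyldiphenylsilyl)oxy]propyl}-3-{[(6,8-dimethoxy-2-oxo-2H-chromen-7-yl)oxy]methyl}-3,4-dimethylpent-4-enoic acid | COc1cc2ccc(=O)oc2c(OC)c1OC[C@](C)(C(C)=C)[C@H](CCCO[Si](c1ccccc1)(c1ccccc1)C(C)(C)C)C(=O)O | intermediate
12 | (2S,3S)-2-{3-[(tert-butyldiphenylsilyl)oxy]propyl}-3-{[(6,8-dimethoxy-2-oxo-2H-chromen-7-yl)oxy]methyl}-3,4-dimethylpent-4-enoyl chloride | COc1cc2ccc(=O)oc2c(OC)c1OC[C@](C)(C(C)=C)[C@H](CCCO[Si](c1ccccc1)(c1ccccc1)C(C)(C)C)C(Cl)=O | intermediate
13 | (4S,5S)-4-{3-[(tert-butyldiphenylsilyl)oxy]propyl}-5-{[(6,8-dimethoxy-2-oxo-2H-chromen-7-yl)oxy]methyl}-2,5,6-trimethylhepta-1,6-dien-3-one | COc1cc2ccc(=O)oc2c(OC)c1OC[C@](C)(C(C)=C)[C@H](CCCO[Si](c1ccccc1)(c1ccccc1)C(C)(C)C)C(=O)C(C)=C | intermediate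
14 | (4S,5S)-4-{3-[(tert-butyldiphenylsilyl)oxy]propyl}-5-{[(6,8-dimethoxy-2-oxo-2H-chromen-7-yl)oxy]methyl}-6-(hydroxymethyl)-2,5-dimethylhepta-1,6-dien-3-one | COc1cc2ccc(=O)oc2c(OC)c1OC[C@](C)(C(=C)CO)[C@H](CCCO[Si](c1ccccc1)(c1ccccc1)C(C)(C)C)C(=O)C(C)=C | intermediate
15 | (3S,4R)-7-[(tert-butyldiphenylsilyl)oxy]-3-{[(6,8-dimethoxy-2-oxo-2H-chromen-7-yl)oxy]methyl}-3-methyl-4-(3-methylbuta-1,3-dien-2-yl)-2-methylideneheptan-1-ol | COc1cc2ccc(=O)oc2c(OC)c1OC[C@](C)(C(=C)CO)[C@H](CCCO[Si](c1ccccc1)(c1ccccc1)C(C)(C)C)C(=C)C(C)=C | intermediate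
16 | tert-butyl{[(4R,5S)-6-(bromomethyl)-5-{[(6,8-dimethoxy-2-oxo-2H-chromen-7-yl)oxy]methyl}-5-methyl-4-(3-methylbuta-1,3-dien-2-yl)hept-6-en-1-yl]oxy}diphenylsilane | COc1cc2ccc(=O)oc2c(OC)c1OC[C@](C)(C(=C)CBr)[C@H](CCCO[Si](c1ccccc1)(c1ccccc1)C(C)(C)C)C(=C)C(C)=C | intermediate
17 | 7-{[(1S,6R)-6-{3-[(tert-butyldiphenylsilyl)oxy]propyl}-1-methyl-2-methylidene-5-(propan-2-ylidene)cyclohexyl]methoxy}-6,8-dimethoxy-2H-chromen-2-one | COc1cc2ccc(=O)oc2c(OC)c1OC[C@]1(C)C(=C)CCC(=C(C)C)[C@H]1CCCO[Si](c1ccccc1)(c1ccccc1)C(C)(C)C | intermediate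
18 | 7-{[(1R,2R,6R)-6-{3-[(tert-butyldiphenylsilyl)oxy]propyl}-1,2-dimethyl-5-(propan-2-ylidene)cyclohexyl]methoxy}-6,8-dimethoxy-2H-chromen-2-one | COc1cc2ccc(=O)oc2c(OC)c1OC[C@]1(C)[C@H](C)CCC(=C(C)C)[C@H]1CCCO[Si](c1ccccc1)(c1ccccc1)C(C)(C)C | intermediate
19 | 7-{[(1R,2R,6R)-6-(3-hydroxypropyl)-1,2-dimethyl-5-(propan-2-ylidene)cyclohexyl]methoxy}-6,8-dimethoxy-2H-chromen-2-one | COc1cc2ccc(=O)oc2c(OC)c1OC[C@]1(C)[C@H](C)CCC(=C(C)C)[C@H]1CCCO | target

## Step count and risks

Total step count: 12. Longest linear sequence: 11 steps (5 to 19, steps 2 to 12).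

**Step 10 (key step).** The stabilised allyl radical may be reduced by the stannane, or may dimerise, before it closes the ring, because an allyl radical adds slowly even to a diene. The fallback sets out from 13 and returns at 18, so it replaces steps 7 to 11. Methylenation of 13 (Zn, CH2Br2, TiCl4) gives the triene F1. Hydroboration of its isolated isopropenyl group with enantiopure 10-trimethylsilyl-9-borabicyclo[3.3.2]decane, followed by NaBO3, gives the primary alcohol F2; the hydrogen delivery is reagent-controlled, and the conjugated diene is far less reactive toward dialkylboranes. I2, PPh3 and imidazole give the primary iodide F3. Bu3SnH and AIBN in benzene at 80 °C then close the same ring bond through the fast 6-endo addition of a non-stabilised primary alkyl radical to the diene terminus and give 18 directly.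

**Step 11.** Hydrogen-atom delivery to the ring radical may show poor facial selectivity, and the coumarin C3=C4 bond may be reduced as well. The fallback sets out from 17 and returns at 18. 9-BBN followed by NaBO3 gives the hydroxymethyl compound F4 together with its C2 epimer F5. Dess–Martin periodinane gives the aldehyde F6 and its epimer F7. DBU in CH2Cl2 equilibrates the mixture to the equatorial aldehyde F6, which is ionic thermodynamic control at the carbon next to the formyl group. NaBH4 in MeOH at 0 °C returns F4 as one epimer. I2, PPh3 and imidazole give the iodomethyl compound F8, and Bu3SnH with AIBN reduces it to 18.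

**Step 5.** The hindered tetrasubstituted allyl ester may rearrange slowly, the enolate geometry may erode, or the enantioselectivity may be low. The fallback sets out from 9 and returns at 11. LDA and TMSCl in THF/DMPU at −78 °C give the Z(O) trimethylsilyl ketene acetal F9. Warming to rt and aqueous work-up give acid 11 as a racemate with its enantiomer F10, through the same chair and so with the same relative configuration. The enantiomers are separated by preparative chromatography on a chiral stationary phase, and 11 goes on to step 6.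

Further compounds
F1 | step 10 | tert-butyl{[(4R,5S)-5-{[(6,8-dimethoxy-2-oxo-2H-chromen-7-yl)oxy]methyl}-5,6-dimethyl-4-(3-methylbuta-1,3-dien-2-yl)hept-6-en-1-yl]oxy}diphenylsilane | COc1cc2ccc(=O)oc2c(OC)c1OC[C@](C)(C(C)=C)[C@H](CCCO[Si](c1ccccc1)(c1ccccc1)C(C)(C)C)C(=C)C(C)=C
F2 | step 10 | (2S,3S,4R)-7-[(tert-butyldiphenylsilyl)oxy]-3-{[(6,8-dimethoxy-2-oxo-2H-chromen-7-yl)oxy]methyl}-2,3-dimethyl-4-(3-methylbuta-1,3-dien-2-yl)heptan-1-ol | COc1cc2ccc(=O)oc2c(OC)c1OC[C@](C)([C@H](C)CO)[C@H](CCCO[Si](c1ccccc1)(c1ccccc1)C(C)(C)C)C(=C)C(C)=C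
F3 | step 10 | tert-butyl{[(4R,5S,6S)-5-{[(6,8-dimethoxy-2-oxo-2H-chromen-7-yl)oxy]methyl}-7-iodo-5,6-dimethyl-4-(3-methylbuta-1,3-dien-2-yl)heptyl]oxy}diphenylsilane | COc1cc2ccc(=O)oc2c(OC)c1OC[C@](C)([C@H](C)CI)[C@H](CCCO[Si](c1ccccc1)(c1ccccc1)C(C)(C)C)C(=C)C(C)=C
F4 | step 11 | 7-{[(1S,2R,6R)-6-{3-[(tert-butyldiphenylsilyl)oxy]propyl}-2-(hydroxymethyl)-1-methyl-5-(propan-2-ylidene)cyclohexyl]methoxy}-6,8-dimethoxy-2H-chromen-2-one | COc1cc2ccc(=O)oc2c(OC)c1OC[C@]1(C)[C@H](CO)CCC(=C(C)C)[C@H]1CCCO[Si](c1ccccc1)(c1ccccc1)C(C)(C)C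
F5 | step 11 | 7-{[(1S,2S,6R)-6-{3-[(tert-butyldiphenylsilyl)oxy]propyl}-2-(hydroxymethyl)-1-methyl-5-(propan-2-ylidene)cyclohexyl]methoxy}-6,8-dimethoxy-2H-chromen-2-one | COc1cc2ccc(=O)oc2c(OC)c1OC[C@]1(C)[C@@H](CO)CCC(=C(C)C)[C@H]1CCCO[Si](c1ccccc1)(c1ccccc1)C(C)(C)C
F6 | step 11 | 7-{[(1S,2R,6R)-6-{3-[(tert-butyldiphenylsilyl)oxy]propyl}-2-formyl-1-methyl-5-(propan-2-ylidene)cyclohexyl]methoxy}-6,8-dimethoxy-2H-chromen-2-one | COc1cc2ccc(=O)oc2c(OC)c1OC[C@]1(C)[C@H](C=O)CCC(=C(C)C)[C@H]1CCCO[Si](c1ccccc1)(c1ccccc1)C(C)(C)C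
F7 | step 11 | 7-{[(1S,2S,6R)-6-{3-[(tert-butyldiphenylsilyl)oxy]propyl}-2-formyl-1-methyl-5-(propan-2-ylidene)cyclohexyl]methoxy}-6,8-dimethoxy-2H-chromen-2-one | COc1cc2ccc(=O)oc2c(OC)c1OC[C@]1(C)[C@@H](C=O)CCC(=C(C)C)[C@H]1CCCO[Si](c1ccccc1)(c1ccccc1)C(C)(C)C
F8 | step 11 | 7-{[(1S,2R,6R)-6-{3-[(tert-butyldiphenylsilyl)oxy]propyl}-2-(iodomethyl)-1-methyl-5-(propan-2-ylidene)cyclohexyl]methoxy}-6,8-dimethoxy-2H-chromen-2-one | COc1cc2ccc(=O)oc2c(OC)c1OC[C@]1(C)[C@H](CI)CCC(=C(C)C)[C@H]1CCCO[Si](c1ccccc1)(c1ccccc1)C(C)(C)C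
F9 | step 5 | Z(O) trimethylsilyl ketene acetal of 9 (chain cis to O–Si) | COc1cc2ccc(=O)oc2c(OC)c1OC/C(C)=C(\C)CO/C(O[Si](C)(C)C)=C/CCCO[Si](c1ccccc1)(c1ccccc1)C(C)(C)C
F10 | step 5 | (2R,3R)-2-{3-[(tert-butyldiphenylsilyl)oxy]propyl}-3-{[(6,8-dimethoxy-2-oxo-2H-chromen-7-yl)oxy]methyl}-3,4-dimethylpent-4-enoic acid | COc1cc2ccc(=O)oc2c(OC)c1OC[C@@](C)(C(C)=C)[C@@H](CCCO[Si](c1ccccc1)(c1ccccc1)C(C)(C)C)C(=O)O
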